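The quinolone is cut at N1–C8a and C4–C4a. C4a and C8a are the only atoms at which the otherwise unsubstituted benzo ring (C4a, C5–C8, C8a) meets the heterocyclic half, whose N1, C2, C3(OMe) and C4 are all substituted. Because these two atoms are adjacent, the benzo ring can be delivered as benzyne. In one operation an acyclic primary β-enamino ester is N-arylated by benzyne and the ortho aryl anion then acylates itself on the ester, closing the pyridone ring and giving the target without protecting groups. The precursor is the E (N–H···O=C bonded) enamine of an α-methoxy β-keto ester that already carries the complete hydroxyalkyl chain.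

Key step: step 5

Assumption: the target has no stereocentre and no stereogenic double bond, so no enantio- or diastereocontrol is needed. The E geometry of enamine 10 is the only stereo-element on the route and disappears on aromatisation; C2 of 9 is racemic and is erased in step 4.

Step 1
Reactants: 1 dimethyl tridecanedioate
Product: 3 13-methoxy-13-oxotridecanoic acid (monomethyl tridecanedioate), via barium half-ester salt 2 (not isolated)
Conditions: Ba(OH)2·8H2O (0.5 equiv), MeOH, rt; then 2 M HCl, Et2O
Reagents that add atoms: barium hydroxide, [Ba+2].[OH-].[OH-]
Why: Partial saponification of a symmetrical diester with half an equivalent of barium hydroxide should stop at the half ester, because its barium salt 2 is expected to be sparingly soluble in methanol and to leave the solution before the second ester is attacked, and acidification then frees 3.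

Step 2
Reactants: 3 13-methoxy-13-oxotridecanoic acid; 4 methylmagnesium bromide
Product: 5 13-hydroxy-13-methyltetradecanoic acid
Conditions: MeMgBr (3.5 equiv), THF, 0 °C to rt; then cold 1 M HCl to pH 3
Reagents that add atoms: methylmagnesium bromide (compound 4), C[Mg]Br
Why: Grignard reaction in which the first equivalent of 4 turns the acid into a carboxylate that resists further attack and two more add to the methyl ester by way of the methyl ketone to give the tertiary alcohol, which should tolerate the brief cold dilute-acid work-up.

Step 3
Reactants: 5 13-hydroxy-13-methyltetradecanoic acid; 6 methyl methoxyacetate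
Product: 9 methyl 15-hydroxy-2-methoxy-15-methyl-3-oxohexadecanoate (racemic at C2), via acyl imidazolide 7 (not isolated), via lithium enolate 8 (not isolated)
Conditions: 5, CDI (1.1 equiv), THF, rt; cannulated into 6 (4.2 equiv)/LDA (4.0 equiv), THF, −78 °C to −20 °C; sat. aq NH4Cl
Reagents that add atoms: none
Why: Crossed Claisen condensation in which the chelated lithium enolate 8 is C-acylated by acyl imidazolide 7; CDI activates the acid without touching the tertiary alcohol, the excess of enolate covers the imidazole N–H, the hydroxyl proton and the acidic C2–H of the product, and the hindered tertiary alkoxide should not compete with the enolate for 7 at −78 °C.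

Step 4
Reactants: 9 methyl 15-hydroxy-2-methoxy-15-methyl-3-oxohexadecanoate
Product: 10 methyl (E)-3-amino-15-hydroxy-2-methoxy-15-methylhexadec-2-enoate (NH2 cis to CO2Me)
Conditions: NH4OAc (10 equiv), MeOH, 4 Å MS, 60 °C; crude product used without chromatography
Reagents that add atoms: ammonium acetate, CC(=O)[O-].[NH4+]
Why: Condensation of ammonia with the ketone of a β-keto ester followed by tautomerisation gives the vinylogous carbamate, whose E geometry (the one the key step needs) is the thermodynamic one because of conjugation and the N–H···O=C hydrogen bond, and the mildly buffered medium leaves the ester and the tertiary alcohol alone.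

Step 5
Reactants: 10 methyl (E)-3-amino-15-hydroxy-2-methoxy-15-methylhexadec-2-enoate; 11 2-(trimethylsilyl)phenyl trifluoromethanesulfonate
Product: 13 2-(12-hydroxy-12-methyltridecyl)-3-methoxyquinolin-4(1H)-one, via benzyne 12 (not isolated)
Conditions: CsF (3 equiv), THF, 65 °C, argon; 11 (0.9 equiv) added slowly by syringe pump
Reagents that add atoms: none
Why: Proposed new method: fluoride removes the silyl group of 11 with loss of triflate to give benzyne 12; the enamine nitrogen of 10 adds to it (N1–C8a), which makes nitrogen an ammonium centre, switches off its vinylogous donation into the ester and places an aryl anion ortho to it, and this anion adds to the ester carbonyl held cis by the E geometry (C4–C4a) and expels methoxide, which takes up the N–H proton. The closest known reaction type is the CsF-mediated union of arynes with methyl anthranilates or salicylates to give acridones and xanthones by heteroatom arylation and intramolecular acyl substitution, in which an acyclic, fully substituted primary β-enamino ester has not been used. The pyridone ring closes by 6-exo-trig attack of the aryl anion on the ester C=O. No stereocentre is created and symmetrical benzyne raises no regiochemical question. The step needs N- over C-arylation, which should follow because C2 of 10 already bears OMe and CO2Me and could react only by building a quaternary centre, and it needs acyl capture to outrun protonation of the aryl anion, which the preorganised cis ester, THF as a non-acidic medium and the slow release of 12 by sparingly soluble CsF should favour. A second arylation at the quinolone N–H is limited by keeping 11 as the limiting component, and the hindered tertiary alcohol is a much poorer aryne trap than the enamine nitrogen.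

Compound list
1 | dimethyl tridecanedioate (dimethyl brassylate) | COC(=O)CCCCCCCCCCCC(=O)OC | starting material
2 | barium bis(13-methoxy-13-oxotridecanoate), formed in the flask | COC(=O)CCCCCCCCCCCC(=O)[O-].COC(=O)CCCCCCCCCCCC(=O)[O-].[Ba+2] | intermediate
3 | 13-methoxy-13-oxotridecanoic acid (monomethyl tridecanedioate) | COC(=O)CCCCCCCCCCCC(=O)O | intermediate
4 | methylmagnesium bromide | C[Mg]Br | starting material
5 | 13-hydroxy-13-methyltetradecanoic acid | CC(C)(O)CCCCCCCCCCCC(=O)O | intermediate
6 | methyl methoxyacetate | COCC(=O)OC | starting material
7 | 13-hydroxy-1-(1H-imidazol-1-yl)-13-methyltetradecan-1-one (acyl imidazolide of 5), formed in the flask | CC(C)(O)CCCCCCCCCCCC(=O)n1ccnc1 | intermediate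
8 | lithium (E)-1,2-dimethoxyethen-1-olate (chelated enolate of 6, O–Li cis to the α-OMe), formed in the flask | [Li+].[O-]/C(OC)=C\OC | intermediate
9 | methyl 15-hydroxy-2-methoxy-15-methyl-3-oxohexadecanoate (racemic at C2) | COC(=O)C(OC)C(=O)CCCCCCCCCCCC(C)(C)O | intermediate
10 | methyl (E)-3-amino-15-hydroxy-2-methoxy-15-methylhexadec-2-enoate (NH2 cis to CO2Me) | N/C(CCCCCCCCCCCC(C)(C)O)=C(/OC)C(=O)OC | intermediate
11 | 2-(trimethylsilyl)phenyl trifluoromethanesulfonate | C[Si](C)(C)c1ccccc1OS(=O)(=O)C(F)(F)F | starting material
12 | benzyne (1,2-didehydrobenzene), formed in the flask | C1#CC=CC=C1 | intermediate
13 | 2-(12-hydroxy-12-methyltridecyl)-3-methoxyquinolin-4(1H)-one | COc1c(CCCCCCCCCCCC(C)(C)O)[nH]c2ccccc2c1=O | target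

Total step count: 5
Longest linear sequence: 5 steps (1 → 3 → 5 → 9 → 10 → 13)

Steps most likely to fail

Step 5 (the proposed new method). The aryl anion may be protonated before it reaches the ester, the enamine may react through carbon, or the product may be arylated a second time. The fallback is the classical Conrad–Limpach synthesis, which is established for 2-alkyl-4-quinolones bearing a C3 substituent. It sets out from 9: condensation with aniline (cat. AcOH, 4 Å MS, CH2Cl2, rt to 40 °C) should give methyl (E)-3-anilino-15-hydroxy-2-methoxy-15-methylhexadec-2-enoate F1. Brief heating of this compound in diphenyl ether at about 250 °C under neutral conditions should close the ring with loss of methanol and rejoin the route at 13. The same compound is what the aryne step would leave if it stopped after N-arylation, so such material would be cyclised in the same way. This path needs neither 10 nor step 4.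

Step 3. The tertiary alkoxide may be O-acylated to oligoesters, the enolate may self-condense, or acylation may stall as imidazole and the product drain the base. The fallback builds the β-keto ester under near-neutral conditions and brings in the C2 oxygen afterwards. It sets out from 5 by way of the same acyl imidazolide 7: decarboxylative Claisen condensation with potassium methyl malonate, MgCl2 and Et3N (Masamune–Brooks conditions, THF/MeCN, rt) should give methyl 15-hydroxy-15-methyl-3-oxohexadecanoate F2. Regitz diazo transfer (p-ABSA, Et3N, MeCN) should give methyl 2-diazo-15-hydroxy-15-methyl-3-oxohexadecanoate F3. Rh2(OAc)4-catalysed O–H insertion into methanol (MeOH/CH2Cl2, rt) then installs the methoxy group and rejoins the route at 9.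

Step 1. Hydrolysis may run on to the diacid, or unreacted diester may be carried along with the precipitate, so that the half ester is recovered poorly or impure. The fallback moves the desymmetrisation to the Grignard stage. It sets out from 1 and 4: MeMgBr (about 2 equiv, THF, 0 °C) converts each ester that reacts fully to the tertiary alcohol, because the intermediate ketone is more reactive than an ester. This should give methyl 13-hydroxy-13-methyltetradecanoate F4, a neutral mono-adduct that is separated by chromatography from unreacted 1 and doubly reacted material. Saponification (LiOH, THF/H2O, rt) rejoins the route at 5.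

Further compounds
F1 | step 5 | methyl (E)-3-anilino-15-hydroxy-2-methoxy-15-methylhexadec-2-enoate | c1ccccc1N/C(CCCCCCCCCCCC(C)(C)O)=C(/OC)C(=O)OC
F2 | step 3 | methyl 15-hydroxy-15-methyl-3-oxohexadecanoate | COC(=O)CC(=O)CCCCCCCCCCCC(C)(C)O
F3 | step 3 | methyl 2-diazo-15-hydroxy-15-methyl-3-oxohexadecanoate | COC(=O)C(=[N+]=[N-])C(=O)CCCCCCCCCCCC(C)(C)O
F4 | step 1 | methyl 13-hydroxy-13-methyltetradecanoate | COC(=O)CCCCCCCCCCCC(C)(C)O
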